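## Structural features

The target is an ent-labdane diterpenoid (labdane locants C1–C20 are used throughout). It is a trans-fused decalin in which rings A and B share the C5–C10 bond; ring A carries the C4 gem-dimethyl group and the angular C20 methyl sits on C10. C9 bears a six-carbon side chain ending in a (12Z)-3-methyl-1,3-diene (C12=C13 trisubstituted and Z, C14=C15 terminal). Every carbon of ring B that can be stereogenic is so: C5, C6, C7, C8, C9 and C10 are contiguous, with a secondary hydroxyl at C6, an acetate at C7 and a tertiary carbinol at C8 (C17 methyl). On the chair the three oxygens and the C9 chain are equatorial and C17 and C20 are syn-axial; the configuration is (5R,6S,7R,8R,9S,10R). The fragile groups are the Z-diene next to a tertiary alcohol (acid-promoted ionisation, cyclisation, isomerisation, oxidation), the C7 acetate between two free hydroxyls (acyl migration under base) and, at the ketone stage, the α-ketol array. The real difficulty is the quaternary C10 flanked by two stereocentres across a trans ring fusion, the differentiation of three neighbouring oxygens on a fully substituted ring B, and the Z-trisubstituted diene. The key step exploits ring B as the cyclohexene of a C5=C6–C7(OSi)=C8 diene and a C9=C10 dienophile joined through C1–C4: it closes rings A and B, sets C5, C9 and C10, installs the C7 oxygen and leaves a regiodefined enol ether for oxygenation of C6 and then C8.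

## Logic of the disconnections

26 from 25: the C13–C14 bond between the two alkenes is cut. The diene is the most fragile unit and is made last; 25 carries a vinyl iodide that survives acid, base, hydride and oxidants. The forward step must be a stereoretentive sp2–sp2 coupling under neutral conditions that tolerate the acetate and two free hydroxyls.

25 from 24, 23 and 22: the O6–Si bond, the O7–acetyl bond and the C7–H bond are cut in turn. The silyl group on O6 distinguishes O6 from O7, so the acetate goes on unambiguously, and a ketone at C7 is simpler than the carbinol. The forward steps demand hydride delivery to the axial position of C7 and a desilylation that does not move the acetate.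

22 from 20: the C8–O bond is cut. The C7 ketone is the only function that can activate C8, and removing the tertiary hydroxyl removes a stereocentre. The forward step needs enolisation towards C8 rather than C6 and oxygen delivery anti to C20.

20 from 19: the C12=C13 double bond is cut. The Z-iodoalkene geometry can be set by an α-iodo ylide, and 19 is a simple aldehyde. The forward olefination must be Z-selective and must choose the aldehyde over the C7 ketone.

19 from 17: the C11–C12 bond is cut. C11 is the carbon that activated the dienophile, and the side chain needs it as a methylene with one more carbon attached. The forward step is a one-carbon homologation of a hindered aldehyde.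

17 from 16 and 15: the C11–S and then the C11–N bond are cut. A thioester can be reduced to the aldehyde without touching the C7 ketone, and its formation releases the auxiliary. The forward cleavage must occur at the hindered exocyclic carbonyl and not in the oxazolidinone ring.

15 from 13: the C6–O bond is cut. The enol ether of 13 makes C6 the nucleophilic carbon, and the silyl group that migrates protects O6. The forward epoxidation must take place on the face away from C19 and C20.

13 from 12: the C5–C10 and C8–C9 bonds are cut. This opens both rings and removes four stereocentres, leaving an acyclic triene whose stereochemistry lies only in three alkene geometries and the auxiliary. The forward cycloaddition must be trans-fusing and selective for one π-face.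

12 from 4 and 10: the C1–C10 bond (sp3–sp2) is cut. The E-geometry of the enimide is the only source of the C9/C10 relationship, and a stereospecific coupling of a preformed E-enol triflate fixes it, which olefination of a methyl ketone would not. It also splits 12 into two fragments of similar size. The forward step needs hydroboration of the terminal alkene only, coupling with retention, and survival of the silyl enol ether.

4 from 3, and 3 from 1 and 2: the O–Si bond and then the C5=C6 double bond are cut. This leads to a commercial α-quaternary aldehyde and a commercial ketophosphonate. The forward steps need an E-enone and a Z-enol ether.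

10 from 7 and 8, 7 from 6, 6 from 5: the N–C11 acyl bond, the ester C–O bond and the enol O–S bond are cut. This leads to the commercial auxiliary and a commercial β-keto ester. The forward demand is an E-configured enol triflate that keeps its geometry through ester cleavage and acylation.

## Other disconnections considered

Alternative 1: The cut is at C1–C10 and C4–C5, so that ring A is formed on a quinone that becomes ring B. In the forward sense, 4-methylpenta-1,3-diene A3 would add to the methyl-bearing alkene of 2,6-dimethyl-1,4-benzoquinone A2 under a chiral oxazaborolidinium Lewis acid, giving the cis-fused enedione A1.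
- In its favour: both components are commercial, the quaternary C10 would be set catalytically in the first step without an auxiliary, and the polarity is matched (the CH2 terminus of A3 bonds to the quinone carbon β to the coordinated carbonyl). On catalytic stereocontrol, matched mechanism and steps to the bicycle it is better than the chosen plan.
- Against it: A3 carries a cis-methyl group on the reacting terminus, which disfavours the s-cis conformer and crowds the forming C4–C5 bond, and the dienophile alkene is trisubstituted, so reactivity is doubtful.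
- Further against it: A1 has C5 with the wrong (cis) configuration, an extra ring A alkene, and a ketone at C9. The whole side chain would have to be added to that hindered carbonyl and the oxygen then removed with control of C9; the C6 ketone and C7=C8 enone would still have to become the 6-OH, 7-OAc, 8-OH array.
- Comparison: A1 fixes one permanent stereocentre where the chosen cycloadduct fixes three with C11 already attached. Its front end is shorter but its back end is longer and less certain.

Alternative 2: The cut is at C7–C8 and C9–C10, so that ring B is built on a preformed ring A. In the forward sense, the ring A silyloxydiene A5 would add to 1-(but-2-ynoyl)-3,5-dimethylpyrazole A6 under Cu(NTf2)2 (divalent copper) with a chiral bis(oxazoline) ligand, giving the 5,8-diene A4.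
- In its favour: ring A comes from cheap cyclogeranyl-type material and the reaction is catalytic and asymmetric. The polarity is matched (the nucleophilic C7 terminus bonds to the β-carbon C8), which is better than the chosen plan. The acyl pyrazole is an easier acyl donor to exchange than a hindered imide, which is also better.
- Against it: the C10 terminus of A5 is fully substituted and the diene is twisted out of the s-cis form by its three ring methyl groups, so the quaternary centre must form intermolecularly at a very hindered carbon.
- Further against it: A4 contains only C10 as a stereocentre. C5 and C9 would have to be set afterwards from two tetrasubstituted or enol-ether alkenes, the oxygen sits on C6 rather than C7, and C7 and C8 would each need a separate stereocontrolled oxygenation.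
- Comparison: one stereocentre in the key step against three; fewer steps to the bicycle but more afterwards.

Alternative 3: The cut is at C4–C5 and C9–C10 of a polyene. In the forward sense, a class 2 diterpene cyclase would protonate the terminal alkene of geranylgeranyl diphosphate A8 and close both rings to ent-copalyl diphosphate A7.
- In its favour: one step forms rings A and B and C5, C9 and C10 in the correct ent series with all twenty skeletal carbons, without protecting groups. On skeletal step economy and stereocontrol this is better than any chemical plan, the chosen one included.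
- Against it: it needs the recombinant enzyme and the diphosphate A8 (or an engineered host), which limits scale and access. A7 has no oxygen at C6 or C7.
- Further against it: the C8=C17 alkene could serve for C8 hydration and allylic oxidation at C7, but C6 is an unactivated methylene next to the gem-dimethyl group. The allylic diphosphate would still have to become the Z-diene.
- Comparison: a cationic cascade under enzyme control against a pericyclic reaction under auxiliary control. The skeleton is far cheaper, but the C6/C7 oxygenation is where the chosen plan is stronger, since its cycloaddition delivers the C7 oxygen and an enol ether for C6.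

Key step: step 7

Remarks on the chemistry (assumptions):
- The auxiliary is used as its (R)-antipode: in the aluminium chelate the benzyl group of the (S)-antipode would cover the Cα-Re face of C9 and lead to the mirror-image decalin.
- The E-enimide is made by a stereospecific coupling of an E-enol triflate, so that the C9=C10 geometry is not left to a ketone olefination.
- C8 in 15–20 is written with the configuration set in step 7; it may epimerise under the basic steps, which does not matter because step 13 re-forms this centre.
- 18 is expected as an E/Z mixture at C11=C12; both isomers hydrolyse to 19.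

## Route

Step 1
Reactants: 1 2,2-dimethylpent-4-enal; 2 diethyl (2-oxobutyl)phosphonate
Product: 3 (E)-6,6-dimethylnona-4,8-dien-3-one
Conditions: Ba(OH)2, THF/H2O (40:1), rt
Reagents that add atoms: none
Why: Horner–Wadsworth–Emmons olefination of a non-enolisable α-quaternary aldehyde with a β-ketophosphonate; the stabilised anion should give the E-enone, and the mild base avoids aldol and Michael side reactions.

Step 2
Reactants: 3 (E)-6,6-dimethylnona-4,8-dien-3-one
Product: 4 tert-butyl{[(2Z,4E)-6,6-dimethylnona-2,4,8-trien-3-yl]oxy}dimethylsilane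
Conditions: TBSOTf, Et3N, CH2Cl2, 0 °C
Reagents that add atoms: tert-butyldimethylsilyl trifluoromethanesulfonate, CC(C)(C)[Si](C)(C)OS(=O)(=O)C(F)(F)F
Why: Soft enolisation of the ethyl enone, whose only enolisable position is the ethyl CH2 because C4 is quaternary, should give the cross-conjugated 2-silyloxydiene; the Z-enol ether (methyl cis to oxygen) is the usual outcome for ethyl ketones and places C17 outside on the diene.

Step 3
Reactants: 5 tert-butyl acetoacetate
Product: 6 tert-butyl (E)-3-{[(trifluoromethyl)sulfonyl]oxy}but-2-enoate
Conditions: Tf2O, aq. Me4NOH, hexanes, 5 °C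
Reagents that add atoms: trifluoromethanesulfonic anhydride, O=S(=O)(OS(=O)(=O)C(F)(F)F)C(F)(F)F
Why: O-triflation of the β-keto ester enolate under biphasic conditions with a non-coordinating tetraalkylammonium counter-ion; without a chelating metal the enolate takes the dipole-minimised geometry, so the E-enol triflate (OTf trans to the ester) should result, which fixes the later C9=C10 geometry.

Step 4
Reactants: 6 tert-butyl (E)-3-{[(trifluoromethyl)sulfonyl]oxy}but-2-enoate
Product: 7 (E)-3-{[(trifluoromethyl)sulfonyl]oxy}but-2-enoic acid
Conditions: TFA, CH2Cl2, rt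
Reagents that add atoms: none
Why: Acidolysis of the tert-butyl ester with loss of 2-methylpropene; the vinyl triflate is stable to acid and keeps its geometry.

Step 5
Reactants: 7 (E)-3-{[(trifluoromethyl)sulfonyl]oxy}but-2-enoic acid; 8 (R)-4-benzyloxazolidin-2-one
Product: 10 (R)-4-benzyl-3-[(E)-3-{[(trifluoromethyl)sulfonyl]oxy}but-2-enoyl]oxazolidin-2-one, via acid chloride 9 (not isolated)
Conditions: (COCl)2, cat. DMF, CH2Cl2, 0 °C → rt; then 8, n-BuLi, THF, −78 °C
Reagents that add atoms: none
Why: Acid chloride formation and N-acylation of the lithiated oxazolidinone at −78 °C, where attack at the acyl chloride is much faster than addition–elimination at the triflate-bearing carbon; the alkene geometry is not touched.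

Step 6
Reactants: 4 tert-butyl{[(2Z,4E)-6,6-dimethylnona-2,4,8-trien-3-yl]oxy}dimethylsilane; 10 (R)-4-benzyl-3-[(E)-3-{[(trifluoromethyl)sulfonyl]oxy}but-2-enoyl]oxazolidin-2-one
Product: 12 (R)-4-benzyl-3-[(2E,8E,10Z)-10-(tert-butyldimethylsilyloxy)-3,7,7-trimethyldodeca-2,8,10-trienoyl]oxazolidin-2-one, via alkylborane 11 (not isolated)
Conditions: 9-BBN, THF, 0 °C → rt; then 10, PdCl2(dppf), AsPh3, K3PO4 (aq.), DMF, rt
Reagents that add atoms: none
Why: Anti-Markovnikov hydroboration by 9-BBN should be selective for the monosubstituted terminal alkene over the hindered disubstituted alkene and the trisubstituted enol ether; B-alkyl Suzuki–Miyaura coupling with the enol triflate proceeds with retention, so the E-enimide (C20 cis to the carbonyl) is expected as a single isomer.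

Step 7
Reactants: 12 (R)-4-benzyl-3-[(2E,8E,10Z)-10-(tert-butyldimethylsilyloxy)-3,7,7-trimethyldodeca-2,8,10-trienoyl]oxazolidin-2-one
Product: 13 (R)-4-benzyl-3-{[(1R,2S,4aR,8aR)-3-(tert-butyldimethylsilyloxy)-2,5,5,8a-tetramethyl-1,2,4a,5,6,7,8,8a-octahydronaphthalen-1-yl]carbonyl}oxazolidin-2-one
Conditions: Me2AlCl (1.5 equiv), CH2Cl2, −30 → 0 °C; then 1 N HCl
Reagents that add atoms: none
Why: Excess Me2AlCl should convert the imide into the cationic bidentate chelate, in which the enoyl group is locked s-cis (the C20 methyl, cis to the carbonyl, rules out s-trans) and its LUMO is lowered, and the tethered diene then adds in a concerted, asynchronous, suprafacial [4+2] cycloaddition. The closest known reaction type is the Lewis acid-promoted intramolecular Diels–Alder reaction of (E,E,E)-trienimides that carry oxazolidinone auxiliaries. Ring B is the cycloaddition ring, closed by the new C5–C10 and C8–C9 bonds, and ring A is the tether ring, closed by the same C5–C10 bond through a chair-like folding of the C1–C4 chain (1,7,9-decatriene mode, tether on the dienophile carbon remote from the carbonyl). C9 and C10 are set relative to each other by the E-geometry of the enimide, so C11 and C20 end cis, and C8 by the Z-enol ether, which keeps C17 in the outside position (this centre is re-made later). C5 is set relative to C10 by the carbonyl-endo, tether-exo transition state that Lewis acid activation favours, which gives the trans ring fusion. The absolute configuration comes from the auxiliary: in the chelate the benzyl group of the (R)-oxazolidinone covers the Cα-Si face of C9, so the diene adds to the Cα-Re face and the (5R,9R,10R) adduct should result. The step therefore needs endo (trans-fusing) selectivity and one π-face, secured by the chelated auxiliary and the fixed alkene geometries, with the gem-dimethyl group at C4 favouring the coiled reactive conformer. The polarity mismatch (the nucleophilic diene terminus C8 must bond to the α-carbon C9) is tolerated because the four-carbon tether allows no other regiochemistry, but it makes this the slowest and least certain step.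

Step 8
Reactants: 13 (R)-4-benzyl-3-{[(1R,2S,4aR,8aR)-3-(tert-butyldimethylsilyloxy)-2,5,5,8a-tetramethyl-1,2,4a,5,6,7,8,8a-octahydronaphthalen-1-yl]carbonyl}oxazolidin-2-one
Product: 15 (R)-4-benzyl-3-[(5R,6S,8S,9R,10R)-6-(tert-butyldimethylsilyloxy)-7-oxo-12,13,14,15,16-pentanorlabdan-11-oyl]oxazolidin-2-one, via silyloxy epoxide 14 (not isolated)
Conditions: mCPBA, NaHCO3, CH2Cl2, −20 → 0 °C
Reagents that add atoms: 3-chloroperoxybenzoic acid, OOC(=O)c1cccc(Cl)c1
Why: Rubottom oxidation: the electron-rich C6=C7 enol ether should be epoxidised on the face opposite to the syn-axial C19 and C20 methyl groups and the C8 methyl, and ring opening with 1,4-silyl migration gives the 6-silyloxy-7-ketone with the C6–O bond equatorial (6S). The silyl group ends on O6 and serves as its protecting group.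

Step 9
Reactants: 15 (R)-4-benzyl-3-[(5R,6S,8S,9R,10R)-6-(tert-butyldimethylsilyloxy)-7-oxo-12,13,14,15,16-pentanorlabdan-11-oyl]oxazolidin-2-one
Product: 16 S-ethyl (5R,6S,8S,9R,10R)-6-(tert-butyldimethylsilyloxy)-7-oxo-12,13,14,15,16-pentanorlabdane-11-thioate
Conditions: EtSH, n-BuLi, THF, 0 °C → rt; then aq. NH4Cl
Reagents that add atoms: ethanethiol (as lithium ethanethiolate), CCS
Why: Transthioesterification with lithium ethanethiolate, a small soft nucleophile of the kind used to cleave hindered N-acyloxazolidinones at the exocyclic carbonyl; the ketone and silyl ether are inert and the auxiliary is recovered.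

Step 10
Reactants: 16 S-ethyl (5R,6S,8S,9R,10R)-6-(tert-butyldimethylsilyloxy)-7-oxo-12,13,14,15,16-pentanorlabdane-11-thioate
Product: 17 (5R,6S,8S,9R,10R)-6-(tert-butyldimethylsilyloxy)-7-oxo-12,13,14,15,16-pentanorlabdan-11-al
Conditions: Et3SiH, Pd/C (10%), acetone, rt
Reagents that add atoms: none
Why: Fukuyama reduction: insertion of palladium into the C–S bond and hydride transfer from the silane should stop at the aldehyde and leave the ketone untouched; C9 keeps its configuration with the formyl group equatorial.

Step 11
Reactants: 17 (5R,6S,8S,9R,10R)-6-(tert-butyldimethylsilyloxy)-7-oxo-12,13,14,15,16-pentanorlabdan-11-al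
Product: 19 (5R,6S,8S,9R,10S)-6-(tert-butyldimethylsilyloxy)-7-oxo-13,14,15,16-tetranorlabdan-12-al, via methyl enol ether 18 (not isolated)
Conditions: [Ph3PCH2OMe]Cl, KN(SiMe3)2, THF, −78 → 0 °C; then 1 N HCl, THF, rt
Reagents that add atoms: (methoxymethyl)triphenylphosphonium chloride, COC[P+](c1ccccc1)(c1ccccc1)c1ccccc1.[Cl-]; water, O
Why: Wittig methoxymethylenation of the aldehyde, which is far more reactive than the hindered α,α′-substituted ketone, followed by acid hydrolysis of the enol ether should give the one-carbon homologue; the hindered secondary silyl ether is expected to survive dilute acid.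

Step 12
Reactants: 19 (5R,6S,8S,9R,10S)-6-(tert-butyldimethylsilyloxy)-7-oxo-13,14,15,16-tetranorlabdan-12-al
Product: 20 (5R,6S,8S,9R,10S,12Z)-6-(tert-butyldimethylsilyloxy)-13-iodo-14,15-dinorlabd-12-en-7-one
Conditions: [Ph3PEt]I, n-BuLi, THF, rt; I2, −78 °C; NaN(SiMe3)2, −20 °C; then 19, −78 → −20 °C
Reagents that add atoms: ethyltriphenylphosphonium iodide, CC[P+](c1ccccc1)(c1ccccc1)c1ccccc1.[I-]; iodine, II
Why: Stork–Zhao-type Wittig olefination with the α-iodoethylidene ylide; the non-stabilised α-halo ylide reacts under kinetic control and should give the Z-iodoalkene (iodine cis to C11), and the aldehyde reacts in preference to the hindered ketone.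

Step 13
Reactants: 20 (5R,6S,8S,9R,10S,12Z)-6-(tert-butyldimethylsilyloxy)-13-iodo-14,15-dinorlabd-12-en-7-one
Product: 22 (5R,6S,8R,9S,10R,12Z)-6-(tert-butyldimethylsilyloxy)-8-hydroxy-13-iodo-14,15-dinorlabd-12-en-7-one, via potassium enolate 21 (not isolated)
Conditions: KN(SiMe3)2, THF, −78 °C; 2-(phenylsulfonyl)-3-phenyloxaziridine, −78 °C; then aq. NH4Cl
Reagents that add atoms: 2-(phenylsulfonyl)-3-phenyloxaziridine, O=S(=O)(c1ccccc1)N1OC1c1ccccc1
Why: Enolate hydroxylation with an N-sulfonyloxaziridine: the C7 ketone should enolise towards C8 because H6 is shielded by the syn-axial C19 and C20 methyl groups and deactivated by the α-oxygen. Oxygen is delivered to C8 on the face opposite to the axial C20 methyl, giving the equatorial tertiary hydroxyl with C17 axial (8R).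

Step 14
Reactants: 22 (5R,6S,8R,9S,10R,12Z)-6-(tert-butyldimethylsilyloxy)-8-hydroxy-13-iodo-14,15-dinorlabd-12-en-7-one
Product: 23 (5R,6S,7R,8R,9S,10R,12Z)-6-(tert-butyldimethylsilyloxy)-13-iodo-14,15-dinorlabd-12-ene-7,8-diol
Conditions: NaBH4, MeOH/CH2Cl2, −40 → 0 °C
Reagents that add atoms: none
Why: Borohydride reduction by axial attack at C7 from the face that carries only axial hydrogens (H5, H9), the other face being blocked by the axial C17 methyl, should give the equatorial 7-hydroxyl (7R), trans to both neighbouring oxygens.

Step 15
Reactants: 23 (5R,6S,7R,8R,9S,10R,12Z)-6-(tert-butyldimethylsilyloxy)-13-iodo-14,15-dinorlabd-12-ene-7,8-diol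
Product: 24 (5R,6S,7R,8R,9S,10R,12Z)-6-(tert-butyldimethylsilyloxy)-8-hydroxy-13-iodo-14,15-dinorlabd-12-en-7-yl acetate
Conditions: Ac2O, DMAP, pyridine, CH2Cl2, rt
Reagents that add atoms: acetic anhydride, CC(=O)OC(C)=O
Why: DMAP-catalysed acetylation of the only free secondary hydroxyl; the tertiary C8 hydroxyl is too hindered to react under these conditions and O6 is silylated.

Step 16
Reactants: 24 (5R,6S,7R,8R,9S,10R,12Z)-6-(tert-butyldimethylsilyloxy)-8-hydroxy-13-iodo-14,15-dinorlabd-12-en-7-yl acetate
Product: 25 (5R,6S,7R,8R,9S,10R,12Z)-6,8-dihydroxy-13-iodo-14,15-dinorlabd-12-en-7-yl acetate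
Conditions: HF·pyridine, pyridine, THF, 0 °C → rt
Reagents that add atoms: none
Why: Fluoride cleavage of the secondary silyl ether under buffered, slightly acidic conditions, chosen to suppress migration of the acetate from O7 to O6; it is done before the diene exists so that the acid-sensitive allylic system never meets HF.

Step 17
Reactants: 25 (5R,6S,7R,8R,9S,10R,12Z)-6,8-dihydroxy-13-iodo-14,15-dinorlabd-12-en-7-yl acetate
Product: 26 (5R,6S,7R,8R,9S,10R,12Z)-6,8-dihydroxylabda-12,14-dien-7-yl acetate (CNP0225877.2)
Conditions: CH2=CHSnBu3, Pd2(dba)3, AsPh3, CuI, DMF, rt → 40 °C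
Reagents that add atoms: tributyl(vinyl)stannane, C=C[Sn](CCCC)(CCCC)CCCC
Why: Stille coupling of the Z-vinyl iodide with the vinylstannane proceeds with retention of alkene geometry under neutral conditions that tolerate the acetate and both free hydroxyls, so the 12Z-diene is formed in the last step.

## Compound list

1 | 2,2-dimethylpent-4-enal | C=CCC(C)(C)C=O | starting material
2 | diethyl (2-oxobutyl)phosphonate | CCC(=O)CP(=O)(OCC)OCC | starting material
3 | (E)-6,6-dimethylnona-4,8-dien-3-one | CCC(=O)/C=C/C(C)(C)CC=C | intermediate
4 | tert-butyl{[(2Z,4E)-6,6-dimethylnona-2,4,8-trien-3-yl]oxy}dimethylsilane | C/C=C(O[Si](C)(C)C(C)(C)C)/C=C/C(C)(C)CC=C | intermediate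
5 | tert-butyl acetoacetate | CC(=O)CC(=O)OC(C)(C)C | starting material
6 | tert-butyl (E)-3-{[(trifluoromethyl)sulfonyl]oxy}but-2-enoate | CC(C)(C)OC(=O)/C=C(\C)OS(=O)(=O)C(F)(F)F | intermediate
7 | (E)-3-{[(trifluoromethyl)sulfonyl]oxy}but-2-enoic acid | OC(=O)/C=C(\C)OS(=O)(=O)C(F)(F)F | intermediate
8 | (R)-4-benzyloxazolidin-2-one | O=C1N[C@H](Cc2ccccc2)CO1 | starting material
9 | (E)-3-{[(trifluoromethyl)sulfonyl]oxy}but-2-enoyl chloride | ClC(=O)/C=C(\C)OS(=O)(=O)C(F)(F)F | intermediate
10 | (R)-4-benzyl-3-[(E)-3-{[(trifluoromethyl)sulfonyl]oxy}but-2-enoyl]oxazolidin-2-one | O=C(/C=C(\C)OS(=O)(=O)C(F)(F)F)N1C(=O)OC[C@H]1Cc1ccccc1 | intermediate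
11 | 9-[(5E,7Z)-7-(tert-butyldimethylsilyloxy)-4,4-dimethylnona-5,7-dien-1-yl]-9-borabicyclo[3.3.1]nonane | C/C=C(O[Si](C)(C)C(C)(C)C)/C=C/C(C)(C)CCCB1C2CCCC1CCC2 | intermediate
12 | (R)-4-benzyl-3-[(2E,8E,10Z)-10-(tert-butyldimethylsilyloxy)-3,7,7-trimethyldodeca-2,8,10-trienoyl]oxazolidin-2-one | C/C=C(O[Si](C)(C)C(C)(C)C)/C=C/C(C)(C)CCC/C(C)=C/C(=O)N1C(=O)OC[C@H]1Cc1ccccc1 | intermediate
13 | (R)-4-benzyl-3-{[(1R,2S,4aR,8aR)-3-(tert-butyldimethylsilyloxy)-2,5,5,8a-tetramethyl-1,2,4a,5,6,7,8,8a-octahydronaphthalen-1-yl]carbonyl}oxazolidin-2-one (trans-fused C6=C7 silyl enol ether; labdane locants 5R,8S,9R,10R) | O=C(N1C(=O)OC[C@H]1Cc1ccccc1)[C@@H]1[C@H](C)C(O[Si](C)(C)C(C)(C)C)=C[C@@H]2C(C)(C)CCC[C@]21C | intermediate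
14 | 6,7-epoxide of 13 with the oxygen on the ring face opposite to C20 (7-silyloxy oxirane) | O=C(N1C(=O)OC[C@H]1Cc1ccccc1)[C@@H]1[C@H](C)[C@@]3(O[Si](C)(C)C(C)(C)C)O[C@H]3[C@@H]2C(C)(C)CCC[C@]21C | intermediate
15 | (R)-4-benzyl-3-[(5R,6S,8S,9R,10R)-6-(tert-butyldimethylsilyloxy)-7-oxo-12,13,14,15,16-pentanorlabdan-11-oyl]oxazolidin-2-one | O=C(N1C(=O)OC[C@H]1Cc1ccccc1)[C@@H]1[C@H](C)C(=O)[C@@H](O[Si](C)(C)C(C)(C)C)[C@@H]2C(C)(C)CCC[C@]21C | intermediate
16 | S-ethyl (5R,6S,8S,9R,10R)-6-(tert-butyldimethylsilyloxy)-7-oxo-12,13,14,15,16-pentanorlabdane-11-thioate | CCSC(=O)[C@@H]1[C@H](C)C(=O)[C@@H](O[Si](C)(C)C(C)(C)C)[C@@H]2C(C)(C)CCC[C@]21C | intermediate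
17 | (5R,6S,8S,9R,10R)-6-(tert-butyldimethylsilyloxy)-7-oxo-12,13,14,15,16-pentanorlabdan-11-al | O=C[C@@H]1[C@H](C)C(=O)[C@@H](O[Si](C)(C)C(C)(C)C)[C@@H]2C(C)(C)CCC[C@]21C | intermediate
18 | (5R,6S,8S,9R,10S)-6-(tert-butyldimethylsilyloxy)-12-methoxy-13,14,15,16-tetranorlabd-11-en-7-one (E/Z mixture at C11=C12) | COC=C[C@@H]1[C@H](C)C(=O)[C@@H](O[Si](C)(C)C(C)(C)C)[C@@H]2C(C)(C)CCC[C@]21C | intermediate
19 | (5R,6S,8S,9R,10S)-6-(tert-butyldimethylsilyloxy)-7-oxo-13,14,15,16-tetranorlabdan-12-al | O=CC[C@@H]1[C@H](C)C(=O)[C@@H](O[Si](C)(C)C(C)(C)C)[C@@H]2C(C)(C)CCC[C@]21C | intermediate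
20 | (5R,6S,8S,9R,10S,12Z)-6-(tert-butyldimethylsilyloxy)-13-iodo-14,15-dinorlabd-12-en-7-one | C/C(I)=C/C[C@@H]1[C@H](C)C(=O)[C@@H](O[Si](C)(C)C(C)(C)C)[C@@H]2C(C)(C)CCC[C@]21C | intermediate
21 | potassium enolate of 20 (C7–O−, C7=C8) | C/C(I)=C/C[C@@H]1C(C)=C([O-])[C@@H](O[Si](C)(C)C(C)(C)C)[C@@H]2C(C)(C)CCC[C@]21C.[K+] | intermediate
22 | (5R,6S,8R,9S,10R,12Z)-6-(tert-butyldimethylsilyloxy)-8-hydroxy-13-iodo-14,15-dinorlabd-12-en-7-one | C/C(I)=C/C[C@@H]1[C@@](C)(O)C(=O)[C@@H](O[Si](C)(C)C(C)(C)C)[C@@H]2C(C)(C)CCC[C@]21C | intermediate
23 | (5R,6S,7R,8R,9S,10R,12Z)-6-(tert-butyldimethylsilyloxy)-13-iodo-14,15-dinorlabd-12-ene-7,8-diol | C/C(I)=C/C[C@@H]1[C@@](C)(O)[C@H](O)[C@@H](O[Si](C)(C)C(C)(C)C)[C@@H]2C(C)(C)CCC[C@]21C | intermediate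
24 | (5R,6S,7R,8R,9S,10R,12Z)-6-(tert-butyldimethylsilyloxy)-8-hydroxy-13-iodo-14,15-dinorlabd-12-en-7-yl acetate | C/C(I)=C/C[C@@H]1[C@@](C)(O)[C@H](OC(C)=O)[C@@H](O[Si](C)(C)C(C)(C)C)[C@@H]2C(C)(C)CCC[C@]21C | intermediate
25 | (5R,6S,7R,8R,9S,10R,12Z)-6,8-dihydroxy-13-iodo-14,15-dinorlabd-12-en-7-yl acetate | C/C(I)=C/C[C@@H]1[C@@](C)(O)[C@H](OC(C)=O)[C@@H](O)[C@@H]2C(C)(C)CCC[C@]21C | intermediate
26 | (5R,6S,7R,8R,9S,10R,12Z)-6,8-dihydroxylabda-12,14-dien-7-yl acetate (CNP0225877.2) | C=C/C(C)=C\C[C@@H]1[C@@](C)(O)[C@H](OC(C)=O)[C@@H](O)[C@@H]2C(C)(C)CCC[C@]21C | target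

## Step count and least certain steps

Total step count: 17. Longest linear sequence: 15 steps (steps 3–17, from 5 through 6, 7, 10, 12 and 13 to 26); the branch from 1 is 14 steps long.

Step 7 (key step). The cycloaddition is slow because the enimide is β,β-disubstituted and the diene polarity is mismatched. This gives the stoichiometric aluminium Lewis acid time to strip or protonate the silyl enol ether, and lets facial and endo control erode. The fallback moves stereocontrol from the auxiliary to a chiral catalyst used in small amount and uses a known reaction type, the catalytic enantioselective intramolecular Diels–Alder reaction of trienimides. It sets out from acid chloride 9 and comes back at thioester 16. Acid chloride 9 would acylate lithiated oxazolidin-2-one to give the achiral imide triflate F1. Coupling of F1 with alkylborane 11 as in step 6 would give the achiral trienimide F2. Cyclisation with Cu(SbF6)2 and a C2-symmetric tert-butyl bis(oxazoline) ligand (divalent copper, catalytic, CH2Cl2, rt) would give the achiral-imide cycloadduct F3; the ligand antipode would be chosen so that its tert-butyl group covers the Cα-Si face of the square-planar chelate. Oxidation with mCPBA as in step 8 would pass through the silyloxy epoxide F4 to the keto imide F5, and lithium ethanethiolate would then give 16.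

Step 6. Under the aqueous basic coupling conditions the silyl enol ether may hydrolyse, or hydroxide may add to the β-triflyloxy enimide, before transmetallation occurs. The fallback moves the coupling to a stage without an enol ether. It sets out from aldehyde 1 and comes back at 12. Aldehyde 1 would be protected with ethylene glycol (PPTS, benzene, reflux) as the dioxolane F6. Hydroboration with 9-BBN would give the alkylborane F7, and coupling with 10 under the conditions of step 6 would give the imide acetal F8. Aqueous acid would release the aldehyde imide F9, olefination with 2 as in step 1 would give the enone imide F10, and silylation as in step 2 would give 12.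

Step 9. Exocyclic cleavage at the very hindered C11 carbonyl (flanked by quaternary C10 and tertiary C8) may be slow, so that ring opening of the oxazolidinone competes. The fallback replaces the thiolate by hydroperoxide and reaches the aldehyde through an acid chloride, which also bypasses step 10. It sets out from 15 and comes back at 17. LiOH and H2O2 (THF/H2O, 0 °C) would give the carboxylic acid F11. Oxalyl chloride with catalytic DMF would give the acid chloride F12, and LiAlH(Ot-Bu)3 (THF, −78 °C) would reduce it to 17 without touching the ketone.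

Step 13. Enolisation may be incomplete or may occur at the wrong site, or the oxaziridine may approach the wrong face of the crowded tetrasubstituted enolate. The fallback replaces enolate oxidation by a second Rubottom-type oxidation. It sets out from 20 and comes back at 22. Soft enolisation with TMSOTf and Et3N (CH2Cl2, 0 °C) would give the tetrasubstituted trimethylsilyl enol ether F13. mCPBA with NaHCO3 would epoxidise it on the face opposite to C20 to the silyloxy epoxide F14, which on mildly acidic work-up would collapse to 22.

## Further compounds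

F1 | step 7 | 3-[(E)-3-{[(trifluoromethyl)sulfonyl]oxy}but-2-enoyl]oxazolidin-2-one | O=C(/C=C(\C)OS(=O)(=O)C(F)(F)F)N1C(=O)OCC1
F2 | step 7 | 3-[(2E,8E,10Z)-10-(tert-butyldimethylsilyloxy)-3,7,7-trimethyldodeca-2,8,10-trienoyl]oxazolidin-2-one | C/C=C(O[Si](C)(C)C(C)(C)C)/C=C/C(C)(C)CCC/C(C)=C/C(=O)N1C(=O)OCC1
F3 | step 7 | 3-{[(1R,2S,4aR,8aR)-3-(tert-butyldimethylsilyloxy)-2,5,5,8a-tetramethyl-1,2,4a,5,6,7,8,8a-octahydronaphthalen-1-yl]carbonyl}oxazolidin-2-one | O=C(N1C(=O)OCC1)[C@@H]1[C@H](C)C(O[Si](C)(C)C(C)(C)C)=C[C@@H]2C(C)(C)CCC[C@]21C
F4 | step 7 | 6,7-epoxide of F3 with the oxygen on the ring face opposite to C20 | O=C(N1C(=O)OCC1)[C@@H]1[C@H](C)[C@@]3(O[Si](C)(C)C(C)(C)C)O[C@H]3[C@@H]2C(C)(C)CCC[C@]21C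
F5 | step 7 | 3-[(5R,6S,8S,9R,10R)-6-(tert-butyldimethylsilyloxy)-7-oxo-12,13,14,15,16-pentanorlabdan-11-oyl]oxazolidin-2-one | O=C(N1C(=O)OCC1)[C@@H]1[C@H](C)C(=O)[C@@H](O[Si](C)(C)C(C)(C)C)[C@@H]2C(C)(C)CCC[C@]21C
F6 | step 6 | 2-(2-methylpent-4-en-2-yl)-1,3-dioxolane | C=CCC(C)(C)C1OCCO1
F7 | step 6 | 9-[4-(1,3-dioxolan-2-yl)-4-methylpentyl]-9-borabicyclo[3.3.1]nonane | CC(C)(CCCB1C2CCCC1CCC2)C1OCCO1
F8 | step 6 | (R)-4-benzyl-3-[(E)-7-(1,3-dioxolan-2-yl)-3,7-dimethyloct-2-enoyl]oxazolidin-2-one | O=C(/C=C(\C)CCCC(C)(C)C1OCCO1)N1C(=O)OC[C@H]1Cc1ccccc1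
F9 | step 6 | (R)-4-benzyl-3-[(E)-3,7,7-trimethyl-8-oxooct-2-enoyl]oxazolidin-2-one | O=CC(C)(C)CCC/C(C)=C/C(=O)N1C(=O)OC[C@H]1Cc1ccccc1
F10 | step 6 | (R)-4-benzyl-3-[(2E,8E)-3,7,7-trimethyl-10-oxododeca-2,8-dienoyl]oxazolidin-2-one | CCC(=O)/C=C/C(C)(C)CCC/C(C)=C/C(=O)N1C(=O)OC[C@H]1Cc1ccccc1
F11 | step 9 | (5R,6S,8S,9R,10R)-6-(tert-butyldimethylsilyloxy)-7-oxo-12,13,14,15,16-pentanorlabdan-11-oic acid | OC(=O)[C@@H]1[C@H](C)C(=O)[C@@H](O[Si](C)(C)C(C)(C)C)[C@@H]2C(C)(C)CCC[C@]21C
F12 | step 9 | (5R,6S,8S,9R,10R)-6-(tert-butyldimethylsilyloxy)-7-oxo-12,13,14,15,16-pentanorlabdan-11-oyl chloride | ClC(=O)[C@@H]1[C@H](C)C(=O)[C@@H](O[Si](C)(C)C(C)(C)C)[C@@H]2C(C)(C)CCC[C@]21C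
F13 | step 13 | (5R,6S,9S,10S,12Z)-6-(tert-butyldimethylsilyloxy)-13-iodo-7-(trimethylsilyloxy)-14,15-dinorlabda-7,12-diene | C/C(I)=C/C[C@@H]1C(C)=C(O[Si](C)(C)C)[C@@H](O[Si](C)(C)C(C)(C)C)[C@@H]2C(C)(C)CCC[C@]21C
F14 | step 13 | 7,8-epoxide of F13 with the oxygen on the ring face opposite to C20 | C/C(I)=C/C[C@@H]1[C@@]3(C)O[C@@]3(O[Si](C)(C)C)[C@@H](O[Si](C)(C)C(C)(C)C)[C@@H]2C(C)(C)CCC[C@]21C
A1 | alternative 1 | cis-fused ring A cyclohexene–ring B enedione adduct | O=C1C(C)=CC(=O)[C@H]2C(C)(C)C=CC[C@]21C
A2 | alternative 1 | 2,6-dimethyl-1,4-benzoquinone | O=C1C(C)=CC(=O)C=C1C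
A3 | alternative 1 | 4-methylpenta-1,3-diene | C=CC=C(C)C
A4 | alternative 2 | bicyclic 5,8-diene with C6 silyl enol ether and C9 acyl pyrazole | Cc1cc(C)n(n1)C(=O)C1=C(C)CC(O[Si](C)(C)C(C)(C)C)=C2C(C)(C)CCC[C@]21C
A5 | alternative 2 | tert-butyldimethyl{[1-(2,6,6-trimethylcyclohex-1-en-1-yl)vinyl]oxy}silane | C=C(O[Si](C)(C)C(C)(C)C)C1=C(C)CCCC1(C)C
A6 | alternative 2 | 1-(but-2-ynoyl)-3,5-dimethylpyrazole | CC#CC(=O)n1nc(C)cc1C
A7 | alternative 3 | ent-copalyl diphosphate | OP(O)(=O)OP(=O)(O)OC/C=C(\C)CC[C@@H]1C(=C)CC[C@@H]2C(C)(C)CCC[C@]21C
A8 | alternative 3 | (2E,6E,10E)-geranylgeranyl diphosphate | CC(C)=CCC/C(C)=C/CC/C(C)=C/CC/C(C)=C/COP(=O)(O)OP(=O)(O)O
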